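## Retrosynthetic overview
1. Ring A (cyclohexene), ring B (cyclopentanone) and four stereocentres (C3a, C4, C5, C7a) form together in the last step. This is an endo intramolecular Diels-Alder reaction of the unprotected linear tetraene keto acid, the presumed biosynthetic precursor itself, and nothing follows the cycloaddition.
2. The fragile keto acid is released only in the flask, by oxidising the carbinol of the linear hydroxy acid.
3. The chain is cut at that carbinol. An auxiliary-controlled vinylogous Mukaiyama aldol joins an α-chiral trienal to the dienol ether of 2-ethylhex-2-enoic acid, which delivers the whole dienophile and the future C3.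
4. The trienal comes from (S)-2-ethylbut-3-en-1-ol by cross metathesis with 2-ethylacrolein, a formyl-ylide Wittig reaction and a benzylphosphonate olefination.
5. That alcohol (future C1) comes from catalytic asymmetric ethylmagnesiation of 2,5-dihydrofuran.

Numbering: target positions use indene numbering (C2 = ketone, C1 and C3 = CH(Et), C3a/C7a = ring fusion, C4 = C(Et)CO2H, C5 = C(Et)(styryl), C7 = C(Et)=). Linear compounds use their own chain numbering.

Assumption: (R,R)-(EBTHI)Zr is taken to give the S alcohol in step 1 and the L-valine-derived auxiliary to give 4S in the aldol of step 9; both controllers are sold as either antipode, so a reversed sense only means swapping the antipode.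

## Route

Step 1
Reactants: 1 2,5-dihydrofuran; 2 ethylmagnesium chloride
Product: 3 (S)-2-ethylbut-3-en-1-ol
Conditions: (R,R)-ethylenebis(4,5,6,7-tetrahydro-1-indenyl)zirconium dichloride, (EBTHI)ZrCl2 (10 mol %), 2 (5 equiv), THF, 22 °C; 1 M HCl quench
Reagents that add atoms: none
Why: In this zirconocene-catalysed asymmetric carbomagnesiation (ethylmagnesiation) the chiral zirconocene-ethene complex differentiates the two enantiotopic alkene carbons of the ring as the site of C-C bond formation and β-alkoxide elimination opens the ring, which sets the future C1 as S (typically ≥95 % ee) and leaves a vinyl group.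

Step 2
Reactants: 3 (S)-2-ethylbut-3-en-1-ol; 4 2-ethylacrolein
Product: 5 (2E,4S)-2,4-diethyl-5-hydroxypent-2-enal
Conditions: second-generation Hoveyda-Grubbs catalyst, RuCl2(H2IMes)(=CH-C6H4-2-OiPr) (5 mol %), 4 (4 equiv), 1,4-benzoquinone (10 mol %), CH2Cl2, 40 °C
Reagents that add atoms: none
Why: Olefin cross metathesis of a terminal alkene with an electron-poor 1,1-disubstituted alkene that does not homodimerise gives the E-trisubstituted enal, the allylic stereocentre is not touched, and benzoquinone suppresses ruthenium hydride isomerisation.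

Step 3
Reactants: 6 propyltriphenylphosphonium bromide; 7 methyl formate
Product: 9 2-(triphenylphosphoranylidene)butanal, via propylidenetriphenylphosphorane 8 (not isolated)
Conditions: KOtBu (1.05 equiv), THF, 0 °C; then 7, 0 °C to rt
Reagents that add atoms: none
Why: This is C-formylation of a non-stabilised Wittig ylide by a formate ester, after which the released methoxide deprotonates the acylphosphonium ion to the stabilised ylide, and no stereocentre is involved.

Step 4
Reactants: 5 (2E,4S)-2,4-diethyl-5-hydroxypent-2-enal; 9 2-(triphenylphosphoranylidene)butanal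
Product: 10 (2E,4E,6S)-2,4,6-triethyl-7-hydroxyhepta-2,4-dienal
Conditions: 9 (1.3 equiv), toluene, 90 °C
Reagents that add atoms: none
Why: A Wittig olefination with a stabilised α-branched ylide gives the E-trisubstituted alkene (formyl trans to the chain), the neutral medium leaves the free alcohol and the remote stereocentre alone, and the more conjugated dienal product reacts more slowly than 5, which limits double homologation.

Step 5
Reactants: 10 (2E,4E,6S)-2,4,6-triethyl-7-hydroxyhepta-2,4-dienal; 11 diethyl benzylphosphonate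
Product: 12 (2S,3E,5E,7E)-2,4,6-triethyl-8-phenylocta-3,5,7-trien-1-ol
Conditions: 11 (2.2 equiv), NaN(SiMe3)2 (2.1 equiv), THF, -78 °C; then 10, -78 to 0 °C
Reagents that add atoms: none
Why: A Horner-Wadsworth-Emmons olefination with a benzylic phosphonate anion gives the E-styrene through reversible addition, the first equivalent of anion only parks the alcohol as its alkoxide, and carbonyl addition at low temperature outruns ε-deprotonation so the stereocentre is kept.

Step 6
Reactants: 12 (2S,3E,5E,7E)-2,4,6-triethyl-8-phenylocta-3,5,7-trien-1-ol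
Product: 13 (2S,3E,5E,7E)-2,4,6-triethyl-8-phenylocta-3,5,7-trienal
Conditions: Dess-Martin periodinane, NaHCO3, CH2Cl2, 0 °C; used crude
Reagents that add atoms: none
Why: Buffered Dess-Martin oxidation stops at the aldehyde, and the α-C-H bond is held in the plane of the neighbouring alkene by allylic 1,3-strain with the vinylic ethyl group, so it overlaps poorly with the π system and neither epimerisation nor alkene migration is expected at 0 °C.

Step 7
Reactants: 14 (E)-2-ethylhex-2-enoic acid; 15 (S)-4-isopropyloxazolidin-2-one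
Product: 17 (S)-3-[(E)-2-ethylhex-2-enoyl]-4-isopropyloxazolidin-2-one, via mixed pivalic anhydride 16 (not isolated)
Conditions: pivaloyl chloride, Et3N, THF, -20 °C; then LiCl, 15, rt
Reagents that add atoms: pivaloyl chloride, CC(C)(C)C(=O)Cl (its atoms stay only in 16)
Why: This is one-pot N-acylation through a mixed anhydride in which the LiCl-activated oxazolidinone attacks the enoyl carbonyl because the pivaloyl carbonyl is shielded by the tert-butyl group, and the auxiliary stereocentre is not affected.

Step 8
Reactants: 17 (S)-3-[(E)-2-ethylhex-2-enoyl]-4-isopropyloxazolidin-2-one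
Product: 18 (S)-3-[(1E,3E)-1-(tert-butyldimethylsilyloxy)-2-ethylhexa-1,3-dien-1-yl]-4-isopropyloxazolidin-2-one
Conditions: NaN(SiMe3)2, TBSCl, THF, -78 °C
Reagents that add atoms: tert-butyldimethylsilyl chloride, CC(C)(C)[Si](C)(C)Cl
Why: γ-Deprotonation of the enoyl imide and O-silylation give the vinylketene silyl N,O-acetal as the 1E,3E isomer because allylic strain turns the terminal ethyl group away from the 2-ethyl group, and no new stereocentre is formed.

Step 9
Reactants: 13 (2S,3E,5E,7E)-2,4,6-triethyl-8-phenylocta-3,5,7-trienal; 18 (S)-3-[(1E,3E)-1-(tert-butyldimethylsilyloxy)-2-ethylhexa-1,3-dien-1-yl]-4-isopropyloxazolidin-2-one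
Product: 19 (S)-3-[(2E,4S,5R,6S,7E,9E,11E)-2,4,6,8,10-pentaethyl-5-hydroxy-12-phenyldodeca-2,7,9,11-tetraenoyl]-4-isopropyloxazolidin-2-one
Conditions: TiCl4 (1.0 equiv), 18 (1.5 equiv), CH2Cl2, -78 to -40 °C; aqueous work-up
Reagents that add atoms: none
Why: In this Kobayashi-type vinylogous Mukaiyama aldol the auxiliary stands perpendicular to the dienol ether and its isopropyl group blocks one face so C4 (future C3) is set as S by reagent control, the open transition state gives the 4,5-anti relation and Felkin-Anh attack on the α-chiral aldehyde gives the 5,6-syn relation so all three elements are matched, the s-trans dienol ether delivers the E-enoyl unit, and the C5 carbinol configuration is later erased.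

Step 10
Reactants: 19 (S)-3-[(2E,4S,5R,6S,7E,9E,11E)-2,4,6,8,10-pentaethyl-5-hydroxy-12-phenyldodeca-2,7,9,11-tetraenoyl]-4-isopropyloxazolidin-2-one
Product: 21 (2E,4S,5R,6S,7E,9E,11E)-2,4,6,8,10-pentaethyl-5-hydroxy-12-phenyldodeca-2,7,9,11-tetraenoic acid, via peroxy acid 20 (not isolated)
Conditions: LiOH, H2O2, THF/H2O, 0 °C; Na2SO3; HCl to pH 3
Reagents that add atoms: hydrogen peroxide, OO
Why: In this hydroperoxide-mediated imide cleavage the small α-effect nucleophile attacks the exocyclic carbonyl, sulfite reduces the peracid salt before acidification so the triene never meets a free peracid, and no stereocentre is α to a carbonyl at this stage so none can epimerise.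

Step 11
Reactants: 21 (2E,4S,5R,6S,7E,9E,11E)-2,4,6,8,10-pentaethyl-5-hydroxy-12-phenyldodeca-2,7,9,11-tetraenoic acid
Product: 23 (1S,3S,3aR,4R,5S,7aR)-1,3,4,5,7-pentaethyl-2-oxo-5-[(E)-2-phenylethenyl]-2,3,3a,4,5,7a-hexahydro-1H-indene-4-carboxylic acid (target), via linear keto acid 22 (not isolated)
Conditions: Dess-Martin periodinane (1.2 equiv), CH2Cl2, 0 °C; dilute with pentane, filter, concentrate cold; then toluene (5 mM), BHT (5 mol %), 85 °C
Reagents that add atoms: none
Why: Dess-Martin oxidation unveils the keto acid, which undergoes a thermal endo (CO2H under the diene, tether exo) intramolecular Diels-Alder reaction in which allylic 1,3-strain at both tether stereocentres lets only one diene face meet one dienophile face and so gives the trans fusion (C3a R, C7a R), suprafacial addition carries the E,E-diene and E-dienophile geometries into the adjacent quaternary centres (C4 R, C5 S), and C1 and C3 end in the all-trans, thermodynamically preferred cyclopentanone arrangement so they do not drift.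

## Compound list
1 | 2,5-dihydrofuran | C1C=CCO1 | starting material
2 | ethylmagnesium chloride | CC[Mg]Cl | starting material
3 | (S)-2-ethylbut-3-en-1-ol | OC[C@@H](CC)C=C | intermediate
4 | 2-ethylacrolein | C=C(CC)C=O | starting material
5 | (2E,4S)-2,4-diethyl-5-hydroxypent-2-enal | OC[C@@H](CC)/C=C(CC)/C=O | intermediate
6 | propyltriphenylphosphonium bromide | CCC[P+](c1ccccc1)(c1ccccc1)c1ccccc1.[Br-] | starting material
7 | methyl formate | COC=O | starting material
8 | propylidenetriphenylphosphorane | CCC=P(c1ccccc1)(c1ccccc1)c1ccccc1 | intermediate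
9 | 2-(triphenylphosphoranylidene)butanal | CCC(C=O)=P(c1ccccc1)(c1ccccc1)c1ccccc1 | intermediate
10 | (2E,4E,6S)-2,4,6-triethyl-7-hydroxyhepta-2,4-dienal | OC[C@@H](CC)/C=C(CC)/C=C(CC)/C=O | intermediate
11 | diethyl benzylphosphonate | CCOP(=O)(Cc1ccccc1)OCC | starting material
12 | (2S,3E,5E,7E)-2,4,6-triethyl-8-phenylocta-3,5,7-trien-1-ol | OC[C@@H](CC)/C=C(CC)/C=C(CC)/C=C/c1ccccc1 | intermediate
13 | (2S,3E,5E,7E)-2,4,6-triethyl-8-phenylocta-3,5,7-trienal | O=C[C@@H](CC)/C=C(CC)/C=C(CC)/C=C/c1ccccc1 | intermediate
14 | (E)-2-ethylhex-2-enoic acid | CCC/C=C(\CC)C(=O)O | starting material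
15 | (S)-4-isopropyloxazolidin-2-one | CC(C)[C@H]1COC(=O)N1 | starting material
16 | (E)-2-ethylhex-2-enoic pivalic anhydride | CCC/C=C(\CC)C(=O)OC(=O)C(C)(C)C | intermediate
17 | (S)-3-[(E)-2-ethylhex-2-enoyl]-4-isopropyloxazolidin-2-one | CCC/C=C(\CC)C(=O)N1[C@@H](C(C)C)COC1=O | intermediate
18 | (S)-3-[(1E,3E)-1-(tert-butyldimethylsilyloxy)-2-ethylhexa-1,3-dien-1-yl]-4-isopropyloxazolidin-2-one | CC/C=C/C(CC)=C(/O[Si](C)(C)C(C)(C)C)N1[C@@H](C(C)C)COC1=O | intermediate
19 | (S)-3-[(2E,4S,5R,6S,7E,9E,11E)-2,4,6,8,10-pentaethyl-5-hydroxy-12-phenyldodeca-2,7,9,11-tetraenoyl]-4-isopropyloxazolidin-2-one | O=C1OC[C@H](C(C)C)N1C(=O)/C(CC)=C/[C@H](CC)[C@H](O)[C@@H](CC)/C=C(CC)/C=C(CC)/C=C/c1ccccc1 | intermediate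
20 | (2E,4S,5R,6S,7E,9E,11E)-2,4,6,8,10-pentaethyl-5-hydroxy-12-phenyldodeca-2,7,9,11-tetraeneperoxoic acid | OOC(=O)/C(CC)=C/[C@H](CC)[C@H](O)[C@@H](CC)/C=C(CC)/C=C(CC)/C=C/c1ccccc1 | intermediate
21 | (2E,4S,5R,6S,7E,9E,11E)-2,4,6,8,10-pentaethyl-5-hydroxy-12-phenyldodeca-2,7,9,11-tetraenoic acid | OC(=O)/C(CC)=C/[C@H](CC)[C@H](O)[C@@H](CC)/C=C(CC)/C=C(CC)/C=C/c1ccccc1 | intermediate
22 | (2E,4S,6S,7E,9E,11E)-2,4,6,8,10-pentaethyl-5-oxo-12-phenyldodeca-2,7,9,11-tetraenoic acid | OC(=O)/C(CC)=C/[C@H](CC)C(=O)[C@@H](CC)/C=C(CC)/C=C(CC)/C=C/c1ccccc1 | intermediate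
23 | (1S,3S,3aR,4R,5S,7aR)-1,3,4,5,7-pentaethyl-2-oxo-5-[(E)-2-phenylethenyl]-2,3,3a,4,5,7a-hexahydro-1H-indene-4-carboxylic acid | CCC1=C[C@@](/C=C/c2ccccc2)(CC)[C@](CC)(C(=O)O)[C@@H]2[C@@H]1[C@H](CC)C(=O)[C@H]2CC | target

Total step count: 11. Longest linear sequence: 8 (steps 1, 2, 4, 5, 6, 9, 10, 11).

## Steps most likely to fail

**Step 11.** In 22 both tether stereocentres are α to the ketone and allylic, and the cycloaddition is slow because it builds two adjacent quaternary centres. If C4 of 22 epimerises, or the enoic acid alkene slips toward the ketone, the cis-fused series opens up. The fallback reverses the order of events and cyclises at the configurationally inert alcohol level. Compound 21 is heated in toluene (BHT, 110 °C) and, under the same allylic-strain control, gives the hydrindene hydroxy acid F1. Dess-Martin oxidation of F1 then gives the target. The fallback sets out from 21 and comes back at 23.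

**Step 9.** TiCl4 may polymerise the styryl triene, epimerise aldehyde 13, or trigger a premature cycloaddition of the chelated imide. The fallback builds the dienophile stepwise, without a strong Lewis acid.
- Commercial (R)-4-benzyl-3-butanoyloxazolidin-2-one (Bu2BOTf, Et3N, -78 °C) adds to 13 in an Evans syn aldol. This is matched with the anti-Felkin preference of Z-boron enolates and gives the syn-aldol imide F2.
- LiBH4 gives the 1,3-diol F3.
- TEMPO/PhI(OAc)2 oxidises only the primary alcohol, giving the β-hydroxy aldehyde F4.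
- Ethyl 2-(triphenylphosphoranylidene)butanoate gives the E-enoate ethyl ester F5.
- LiOH gives the 5-epimeric hydroxy acid F6.
- Dess-Martin oxidation erases the epimeric carbinol.

The fallback sets out from 13 and comes back at 22.

**Step 2.** The allylic branch of 3, combined with a 1,1-disubstituted partner, may make the metathesis sluggish or allow alkene isomerisation. The fallback avoids both the zirconium step and metathesis by using dienol ether 18 a second time. With 1,3,5-trioxane and TiCl4, vinylogous hydroxymethylation on the same open face gives the hydroxymethyl imide F7, which has the same S configuration. Reduction with iBu2AlH (CH2Cl2, -78 °C) then takes the imide directly to the enal. The fallback sets out from 18 and comes back at 5.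

## Further compounds
F1 | step 11 | (1S,2R,3S,3aR,4R,5S,7aR)-1,3,4,5,7-pentaethyl-2-hydroxy-5-[(E)-2-phenylethenyl]-2,3,3a,4,5,7a-hexahydro-1H-indene-4-carboxylic acid | CCC1=C[C@@](/C=C/c2ccccc2)(CC)[C@](CC)(C(=O)O)[C@@H]2[C@@H]1[C@H](CC)[C@@H](O)[C@H]2CC
F2 | step 9 | (R)-4-benzyl-3-[(2R,3S,4S,5E,7E,9E)-2,4,6,8-tetraethyl-3-hydroxy-10-phenyldeca-5,7,9-trienoyl]oxazolidin-2-one | O=C1OC[C@@H](Cc2ccccc2)N1C(=O)[C@H](CC)[C@@H](O)[C@@H](CC)/C=C(CC)/C=C(CC)/C=C/c1ccccc1
F3 | step 9 | (2S,3S,4S,5E,7E,9E)-2,4,6,8-tetraethyl-10-phenyldeca-5,7,9-triene-1,3-diol | OC[C@H](CC)[C@@H](O)[C@@H](CC)/C=C(CC)/C=C(CC)/C=C/c1ccccc1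
F4 | step 9 | (2R,3S,4S,5E,7E,9E)-2,4,6,8-tetraethyl-3-hydroxy-10-phenyldeca-5,7,9-trienal | O=C[C@H](CC)[C@@H](O)[C@@H](CC)/C=C(CC)/C=C(CC)/C=C/c1ccccc1
F5 | step 9 | ethyl (2E,4S,5S,6S,7E,9E,11E)-2,4,6,8,10-pentaethyl-5-hydroxy-12-phenyldodeca-2,7,9,11-tetraenoate | CCOC(=O)/C(CC)=C/[C@H](CC)[C@@H](O)[C@@H](CC)/C=C(CC)/C=C(CC)/C=C/c1ccccc1
F6 | step 9 | (2E,4S,5S,6S,7E,9E,11E)-2,4,6,8,10-pentaethyl-5-hydroxy-12-phenyldodeca-2,7,9,11-tetraenoic acid | OC(=O)/C(CC)=C/[C@H](CC)[C@@H](O)[C@@H](CC)/C=C(CC)/C=C(CC)/C=C/c1ccccc1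
F7 | step 2 | (S)-3-[(2E,4S)-2,4-diethyl-5-hydroxypent-2-enoyl]-4-isopropyloxazolidin-2-one | O=C1OC[C@H](C(C)C)N1C(=O)/C(CC)=C/[C@H](CC)CO
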